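**Assumption:** lignan locants are C7 = aryl-bearing ring carbon, C8 = CH2OH-bearing carbon, C8' = syringylmethyl-bearing carbon. The SMILES decodes to 7-aryl/8-CH2OH trans and 8-CH2OH/8'-benzyl cis on the oxolane, and that is the structure planned for. All named reagents are taken as commercial.

## Retrosynthetic overview

1. The tetrahydrofuran is the only ring made, and it is closed last. The C7–O bond comes from oxidative cyclisation of a C2-symmetric (2R,3R)-2,3-bis(syringylmethyl)butane-1,4-diol: one of its two homotopic phenols is dearomatised to a p-quinone methide, which the δ-CH2OH traps. This breaks the C2 symmetry and sets C7.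
2. The C2 diol comes from global hydride reduction of a C2-symmetric bis(N-acyloxazolidinone) carrying aryl pivalates (auxiliary and protecting groups removed together).
3. The C8–C8' bond and both stereocentres come from auxiliary-controlled oxidative enolate homodimerisation of one 3-arylpropanoyl imide.
4. The imide comes from dihydrosinapic acid, pivaloyl chloride (phenol protection and carboxyl activation in one pot) and (S)-4-isopropyl-2-oxazolidinone. The acid comes from syringaldehyde and Meldrum's acid.
5. Both aromatic rings come intact from syringaldehyde.

## Forward route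

**Step 1**
Reactants: 1, syringaldehyde (4-hydroxy-3,5-dimethoxybenzaldehyde); 2, Meldrum's acid
Product: 3, 3-(4-hydroxy-3,5-dimethoxyphenyl)propanoic acid
Conditions: HCO2H–Et3N (5:2), 95–100 °C; then aq. HCl
Reagents that add atoms: Meldrum's acid (2), CC1(C)OC(=O)CC(=O)O1 (supplies the CH2 and CO2H carbons; formate supplies only hydride)
Why: One-pot Knoevenagel condensation, formate conjugate (transfer) reduction of the arylidene Meldrum's acid, then hydrolysis and decarboxylation; the acidic medium keeps the phenol protonated, so no protection is needed and no stereocentre is formed.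

**Step 2**
Reactants: 3; 4, pivaloyl chloride; 5, (S)-4-isopropyl-2-oxazolidinone
Product: 6, (S)-3-[3-(3,5-dimethoxy-4-pivaloyloxyphenyl)propanoyl]-4-isopropyloxazolidin-2-one
Conditions: PivCl (2.5 equiv), Et3N, THF, −20 °C → rt; then LiCl, 5 (1.5 equiv), rt
Reagents that add atoms: pivaloyl chloride (4), CC(C)(C)C(=O)Cl; (S)-4-isopropyl-2-oxazolidinone (5), CC(C)[C@H]1COC(=O)N1
Why: Excess PivCl turns the carboxylate into the mixed pivalic anhydride and esterifies the hindered phenol in the same pot, and the LiCl/Et3N N-acylation of the oxazolidinone (mixed-anhydride method) then occurs at the unhindered acyl carbon; the auxiliary stereocentre is untouched.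

**Step 3**
Reactants: 6 (2 equiv)
Product: 7, (2R,3R)-2,3-bis(3,5-dimethoxy-4-pivaloyloxybenzyl)-1,4-bis[(S)-4-isopropyl-2-oxooxazolidin-3-yl]butane-1,4-dione (C2-symmetric)
Conditions: LDA (1.1 equiv), THF, −78 °C; then TiCl4 (1.1 equiv), −78 °C → rt; chromatography/recrystallisation
Reagents that add atoms: none
Why: Oxidative enolate homocoupling via the Ti(IV) (Z)-enolate; each α-carbon bonds on the face opposite the 4-isopropyl group of the chelated imide (same sense as Evans alkylation), so both C8 and C8' are set R, and the hindered, electron-poor aryl pivalates survive LDA and the oxidant.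

**Step 4**
Reactants: 7
Product: 8, (2R,3R)-2,3-bis(4-hydroxy-3,5-dimethoxybenzyl)butane-1,4-diol (C2-symmetric)
Conditions: LiAlH4 (6 equiv), THF, 0 °C → rt; Rochelle salt, then pH 5 work-up
Reagents that add atoms: none
Why: Hydride reduction cleaves both exocyclic imide carbonyls to CH2OH and both aryl pivalates to free phenols in one operation; hydride addition is faster than enolisation, so the (R,R) centres are not epimerised.

**Step 5 (key step)**
Reactants: 8
Product: 9, (+)-(7S,8R,8'R)-5,5'-dimethoxylariciresinol (target)
Conditions: DDQ (0.9 equiv, added slowly), solid NaHCO3, 1,4-dioxane, rt; recover and recycle 8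
Reagents that add atoms: none
Why: Proposed new method: DDQ dehydrogenates one of the two homotopic 4-alkyl-2,6-dimethoxyphenols to a dearomatised p-quinone methide (closest known chemistry: DDQ oxidation of 2,6-dimethoxy-4-alkylphenols to quinone methides with alcohol trapping, and the quinone-methide ring closures of lignan biosynthesis), and the δ-hydroxyl (C9'–OH) adds 1,6 to C7 to rearomatise and close the oxolane through an envelope transition state with the aryl trans to the adjacent C8–CH2OH (7S); the other CH2OH could only form an oxetane, and buffering suppresses acid-driven aryltetralin formation and C7 scrambling.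

## Compound list

1 | syringaldehyde | COc1cc(C=O)cc(OC)c1O | starting material
2 | Meldrum's acid | CC1(C)OC(=O)CC(=O)O1 | starting material
3 | 3-(4-hydroxy-3,5-dimethoxyphenyl)propanoic acid | COc1cc(CCC(=O)O)cc(OC)c1O | intermediate
4 | pivaloyl chloride | CC(C)(C)C(=O)Cl | starting material
5 | (S)-4-isopropyl-2-oxazolidinone | CC(C)[C@H]1COC(=O)N1 | starting material
6 | (S)-3-[3-(3,5-dimethoxy-4-pivaloyloxyphenyl)propanoyl]-4-isopropyloxazolidin-2-one | CC(C)[C@H]1COC(=O)N1C(=O)CCc1cc(OC)c(OC(=O)C(C)(C)C)c(OC)c1 | intermediate
7 | (2R,3R)-2,3-bis(3,5-dimethoxy-4-pivaloyloxybenzyl)succinoyl bis[(S)-4-isopropyloxazolidin-2-one] | CC(C)[C@H]1COC(=O)N1C(=O)[C@H](Cc1cc(OC)c(OC(=O)C(C)(C)C)c(OC)c1)[C@@H](Cc1cc(OC)c(OC(=O)C(C)(C)C)c(OC)c1)C(=O)N1[C@@H](C(C)C)COC1=O | intermediate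
8 | (2R,3R)-2,3-bis(4-hydroxy-3,5-dimethoxybenzyl)butane-1,4-diol | OC[C@H](Cc1cc(OC)c(O)c(OC)c1)[C@@H](Cc1cc(OC)c(O)c(OC)c1)CO | intermediate
9 | (+)-(7S,8R,8'R)-5,5'-dimethoxylariciresinol | COc1cc(C[C@H]2CO[C@H](c3cc(OC)c(O)c(OC)c3)[C@H]2CO)cc(OC)c1O | target

## Summary

Total steps: 5. Longest linear sequence: 5 (syringaldehyde → 9).

Three steps most likely to fail, each with a fallback that changes the approach:

1. **Step 5** (statistical mono-oxidation; over-oxidation to the bis-cyclised furofuran; C7 epimer; aryltetralin by-product). Fallback: oxidise fully (2.2 equiv DDQ) to C2-symmetric (+)-syringaresinol, then break the symmetry reductively by hydrogenolysis of one benzylic C–O bond (H2, Pd/C, stopped at 1 equiv H2) to give 9. Any syringaresinol formed in the normal run can be recycled the same way.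
2. **Step 3** (moderate yield and diastereoselectivity of the radical-type dimerisation). Fallback: build C8–C8' stepwise instead of by dimerisation. Evans alkylation of 6 with tert-butyl bromoacetate, reduction and lactonisation to the (R)-β-(arylmethyl)-γ-butyrolactone, trans-selective α-benzylation with 4-(bromomethyl)-2,6-dimethoxyphenyl pivalate, then LiAlH4 to the same diol 8.
3. **Step 2** (competing intermolecular aryl-ester formation or incomplete pivaloylation in the one-pot protection/activation). Fallback: change the protecting-group logic. Start from O-benzylsyringaldehyde, carry the benzyl ethers through steps 1–4, and remove them by H2/Pd-C before the DDQ step (two extra steps).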